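**Strategy.** The route rests on disconnecting C1–C10 of the drimane. Ring B (C5–C10), with its oxygen-bearing C9 flanked by the methyl-bearing carbons C8 and C10, is drawn from a 2,6-dimethylphenol whose C5 carries the gem-dimethyl carbon C4 and a Z-allylic methyl carbonate (C3–C1); C6, the para carbon, is blocked by chlorine. A zerovalent palladium catalyst with a chiral phosphoramidite ionises the carbonate, and the phenoxide carbon C10 closes ring A onto C1, which in one operation dearomatises ring B, creates the quaternary stereocentre C10 and leaves a 9-keto-5,7-diene for trans-selective reduction. Methylenation, hydroboration and caffeoylation then complete the target.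

Key step: step 11

Assumption: the sense of induction of the phosphoramidite in step 11 cannot be predicted reliably for this new substrate class; the ligand antipode that places C1 on the Si face of C10 (giving 10S) is to be identified in a first run and used, both antipodes being commercial.

Design remark: C6, para to the phenolic oxygen, is as close to C1 as C10 and would close an equally six-membered ring that rearomatises to a Friedel–Crafts product. It therefore carries a chlorine from step 10 until the dissolving-metal step 12 removes it. The bond formed (C1–C10), the ring closed (ring A) and the carbon skeletons are unchanged: 15 is the chlorine-free precursor, 16 and 17 carry the spectator chlorine. The 10S configuration of 17 is the 10β-methyl configuration of the target (5S,9S,10S).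

Step 1
Reactants: 1 3-bromo-2-methylphenol
Product: 2 1-bromo-3-(methoxymethoxy)-2-methylbenzene
Conditions: MOMCl, iPr2NEt, CH2Cl2, 0 °C to rt
Reagents that add atoms: chloromethyl methyl ether, COCCl
Why: O-alkylation of the phenol gives the methoxymethyl ether, which is inert to the amide base and hydride of the next steps and later serves as the ortho-directing group for the lithiation in step 4.

Step 2
Reactants: 2 1-bromo-3-(methoxymethoxy)-2-methylbenzene; 3 methyl isobutyrate
Product: 5 methyl 2-[3-(methoxymethoxy)-2-methylphenyl]-2-methylpropanoate, via lithium enolate of methyl isobutyrate 4 (not isolated)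
Conditions: Cy2NH, n-BuLi, toluene, 0 °C, then 3; then 2, Pd(dba)2 (2 mol %), P(tBu)3 (2 mol %), rt
Reagents that add atoms: none
Why: Palladium-catalysed α-arylation of the preformed ester enolate (oxidative addition of the aryl bromide to zerovalent palladium, transmetalation, reductive elimination from the bulky P(tBu)3 complex) forges C4–C5 and the quaternary carbon C4 in one step, and this ligand tolerates the single ortho methyl group.

Step 3
Reactants: 5 methyl 2-[3-(methoxymethoxy)-2-methylphenyl]-2-methylpropanoate
Product: 6 2-[3-(methoxymethoxy)-2-methylphenyl]-2-methylpropan-1-ol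
Conditions: LiAlH4, THF, 0 °C
Reagents that add atoms: none
Why: Hydride reduction of the ester gives the neopentyl alcohol, whose alkoxide is compatible with the organolithium base of step 4 where an ester would not be.

Step 4
Reactants: 6 2-[3-(methoxymethoxy)-2-methylphenyl]-2-methylpropan-1-ol
Product: 8 2-[3-(methoxymethoxy)-2,4-dimethylphenyl]-2-methylpropan-1-ol, via dilithiated aryl alkoxide 7 (not isolated)
Conditions: s-BuLi (2.3 equiv), TMEDA, THF, −78 to −40 °C; MeI (1.5 equiv), −78 °C; H2O
Reagents that add atoms: iodomethane, CI
Why: Directed ortho-metalation: after deprotonation of the alcohol the acetal oxygens guide the second equivalent of base to the only free ortho position (C8), and the aryllithium is methylated far faster than the hindered lithium alkoxide, which installs the C12 methyl group.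

Step 5
Reactants: 8 2-[3-(methoxymethoxy)-2,4-dimethylphenyl]-2-methylpropan-1-ol
Product: 9 2-[3-(methoxymethoxy)-2,4-dimethylphenyl]-2-methylpropanal
Conditions: Dess–Martin periodinane, NaHCO3, CH2Cl2, rt
Reagents that add atoms: none
Why: Dess–Martin oxidation under buffered conditions converts the neopentyl alcohol into the non-enolisable aldehyde without touching the acid-sensitive acetal.

Step 6
Reactants: 9 2-[3-(methoxymethoxy)-2,4-dimethylphenyl]-2-methylpropanal; 10 methyl bis(2,2,2-trifluoroethyl)phosphonoacetate
Product: 12 methyl (Z)-4-[3-(methoxymethoxy)-2,4-dimethylphenyl]-4-methylpent-2-enoate, via potassium phosphonate carbanion 11 (not isolated)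
Conditions: KN(SiMe3)2, 18-crown-6, THF, −78 °C
Reagents that add atoms: none
Why: Still–Gennari olefination: the electron-poor trifluoroethyl phosphonate collapses from the kinetic adduct faster than it equilibrates, so the C2=C3 alkene should form with Z geometry, and the aldehyde cannot enolise.

Step 7
Reactants: 12 methyl (Z)-4-[3-(methoxymethoxy)-2,4-dimethylphenyl]-4-methylpent-2-enoate
Product: 13 (Z)-4-[3-(methoxymethoxy)-2,4-dimethylphenyl]-4-methylpent-2-en-1-ol
Conditions: i-Bu2AlH (2.5 equiv), CH2Cl2, −78 °C; aqueous potassium sodium tartrate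
Reagents that add atoms: none
Why: 1,2-Reduction of the unsaturated ester by the aluminium hydride at low temperature gives the allylic alcohol with the Z geometry intact.

Step 8
Reactants: 13 (Z)-4-[3-(methoxymethoxy)-2,4-dimethylphenyl]-4-methylpent-2-en-1-ol
Product: 14 (Z)-4-[3-(methoxymethoxy)-2,4-dimethylphenyl]-4-methylpent-2-en-1-yl methyl carbonate
Conditions: ClCO2Me, pyridine, CH2Cl2, 0 °C
Reagents that add atoms: methyl chloroformate, COC(=O)Cl
Why: Acylation of the primary alcohol installs the carbonate leaving group, which on ionisation also supplies the methoxide base of the key step.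

Step 9
Reactants: 14 (Z)-4-[3-(methoxymethoxy)-2,4-dimethylphenyl]-4-methylpent-2-en-1-yl methyl carbonate
Product: 15 3-[(Z)-5-(methoxycarbonyloxy)-2-methylpent-3-en-2-yl]-2,6-dimethylphenol
Conditions: HCl (1.25 M in MeOH), rt
Reagents that add atoms: none
Why: Acid-catalysed acetal exchange with methanol frees the phenol, while the primary allylic carbonate should neither ionise nor transesterify appreciably under these mild conditions.

Step 10
Reactants: 15 3-[(Z)-5-(methoxycarbonyloxy)-2-methylpent-3-en-2-yl]-2,6-dimethylphenol
Product: 16 4-chloro-3-[(Z)-5-(methoxycarbonyloxy)-2-methylpent-3-en-2-yl]-2,6-dimethylphenol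
Conditions: NCS (1.05 equiv), MeCN, 0 °C to rt, dark
Reagents that add atoms: N-chlorosuccinimide, O=C1CCC(=O)N1Cl
Why: Electrophilic aromatic chlorination para to the hydroxyl: both ortho carbons carry methyl groups, so C6 is the only activated C–H, the electrophile approaches perpendicular to the ring past the neighbouring tertiary alkyl group, and the hindered, inductively deactivated Z-alkene is far less nucleophilic than the phenol.

Step 11
Reactants: 16 4-chloro-3-[(Z)-5-(methoxycarbonyloxy)-2-methylpent-3-en-2-yl]-2,6-dimethylphenol
Product: 17 (10S)-6-chloro-11-nordrima-2,5,7-trien-9-one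
Conditions: Pd2(dba)3·CHCl3 (2.5 mol %), O,O′-(1,1′-binaphthyl-2,2′-diyl) N,N-bis(1-phenylethyl)phosphoramidite (6 mol %; diastereomer with like axial and central configurations, its antipode chosen as stated in the assumption), degassed toluene (0.02 M), 50 °C
Reagents that add atoms: none
Why: Proposed new method: zerovalent palladium adds oxidatively to the Z-allylic carbonate with loss of CO2, the methoxide released deprotonates the phenol, and the anti-configured η3-allylpalladium cation (divalent palladium) is attacked at its unsubstituted terminus C1, on the face away from the metal, by the ortho carbon C10 of the phenoxide, which gives the dienone and returns zerovalent palladium. The closest known reaction type is the palladium- or iridium-catalysed asymmetric intramolecular allylic dearomatization of phenols and naphthols; untested here are closure from a meta-anchored tether onto a methyl-bearing ortho carbon and the creation of a quaternary centre flanked by C5 and C9. Ring A closes as a six-membered ring in the endo sense with respect to the allyl unit (C10 to C1, with the C2=C3 alkene cis inside the ring), the only alternative at C3 being a cyclobutane; the Z geometry of the substrate delivers the required anti allyl directly, and its leakage to the unreactive syn isomer would need a σ-bond from palladium to the neopentyl-type C3 and should be slow. C10, the only stereocentre formed, is controlled by the chiral phosphoramidite on palladium, which selects between the two allyl faces (these interconvert through the η1 complex at C1) and thereby the face of the planar phenoxide that meets C1; the Si face is required for 10S. The step needs C-alkylation at C10 and not at oxygen, C8 or C6: oxygen could only close an eight-membered ring, C8 is out of reach, and C6, which is as close as C10, bears chlorine, so that attack there is disfavoured at a halogen-bearing ipso carbon and could not end in a rearomatised product. The methyl group on C10 forbids tautomerisation back to a phenol, C4 has no hydrogen for diene-forming β-elimination, and high dilution suppresses intermolecular O-allylation.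

Step 12
Reactants: 17 (10S)-6-chloro-11-nordrima-2,5,7-trien-9-one
Product: 20 (5S,10S)-11-nordrima-2,7-dien-9-one, via lithium dienolate 18 (not isolated), via deconjugated 6-en-9-one 19 (not isolated)
Conditions: Li (6 equiv), NH3(l)–THF, t-BuOH (1.5 equiv), −78 °C; isoprene, then solid NH4Cl; NH3 evaporated; NaOMe (0.2 equiv), MeOH, rt
Reagents that add atoms: none
Why: Dissolving-metal (Birch-type) reduction: electron transfer to the linear dienone gives a carbanion at C5 that is protonated axially on the α face, anti to the C10 methyl and the β-methyl on C4, which sets 5S and the trans ring fusion, the vinylic C6–Cl bond is cleaved reductively in the same medium, and base-mediated conjugation of the kinetically protonated ketone then delivers the 7-en-9-one.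

Step 13
Reactants: 20 (5S,10S)-11-nordrima-2,7-dien-9-one
Product: 21 (5S,10S)-11-nordrim-7-en-9-one
Conditions: (Ph3P)3RhCl (5 mol %), H2 (1–3 atm), toluene–EtOH, rt
Reagents that add atoms: none
Why: Homogeneous hydrogenation with the rhodium chloride complex is highly sensitive to alkene substitution, so the cis-disubstituted 2,3-alkene should be saturated while the trisubstituted, conjugated 7,8-alkene and the ketone are left.

Step 14
Reactants: 21 (5S,10S)-11-nordrim-7-en-9-one
Product: 22 (5S,10S)-drima-7,9(11)-diene
Conditions: Ph3PCH3Br (3 equiv), KOtBu (2.9 equiv), toluene, 90 °C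
Reagents that add atoms: methyltriphenylphosphonium bromide, C[P+](c1ccccc1)(c1ccccc1)c1ccccc1.[Br-]
Why: Wittig methylenation with the small, unstabilised ylide at elevated temperature is the standard answer to hindered ketones and adds C11; C10 has no α-hydrogen, and reversible γ-deprotonation only regenerates the same enone.

Step 15
Reactants: 22 (5S,10S)-drima-7,9(11)-diene
Product: 24 (−)-drimenol [(5S,9S,10S)-drim-7-en-11-ol], via B-(drim-7-en-11-yl)-9-borabicyclo[3.3.1]nonane 23 (not isolated)
Conditions: 9-BBN (1.5 equiv), THF, 0 °C to rt; NaOH, H2O2, 0 °C to rt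
Reagents that add atoms: hydrogen peroxide, OO
Why: Hydroboration–oxidation: the bulky borane adds only to the unhindered 1,1-disubstituted 9(11)-alkene with boron on C11, and hydrogen is delivered to C9 from the α face, anti to the adjacent axial C10 methyl, which sets 9S and leaves the hydroxymethyl group equatorial.

Step 16
Reactants: 25 caffeic acid
Product: 27 (E)-3-[3,4-bis(tert-butyldimethylsilyloxy)phenyl]prop-2-enoic acid, via tris-silylated caffeate 26 (not isolated)
Conditions: TBSCl (3.5 equiv), imidazole, DMF, rt; then AcOH–THF–H2O, rt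
Reagents that add atoms: tert-butyldimethylsilyl chloride, CC(C)(C)[Si](C)(C)Cl
Why: Exhaustive silylation followed by selective hydrolysis of the much more labile silyl ester masks the oxidation-prone catechol as its bis-silyl ether and leaves the free acid.

Step 17
Reactants: 24 (−)-drimenol; 27 (E)-3-[3,4-bis(tert-butyldimethylsilyloxy)phenyl]prop-2-enoic acid
Product: 28 (5S,9S,10S)-drim-7-en-11-yl (E)-3-[3,4-bis(tert-butyldimethylsilyloxy)phenyl]prop-2-enoate
Conditions: DCC, DMAP (cat.), CH2Cl2, 0 °C to rt
Reagents that add atoms: none
Why: Steglich esterification through the O-acylisourea and the acylpyridinium ion acylates the neopentyl-type primary alcohol under neutral conditions that leave the trisubstituted alkene and the E-cinnamate untouched.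

Step 18
Reactants: 28 (5S,9S,10S)-drim-7-en-11-yl (E)-3-[3,4-bis(tert-butyldimethylsilyloxy)phenyl]prop-2-enoate
Product: 29 (5S,9S,10S)-drim-7-en-11-yl (E)-3-(3,4-dihydroxyphenyl)prop-2-enoate (CNP0265201.1)
Conditions: Bu4NF (2.2 equiv), AcOH (2.5 equiv), THF, 0 °C
Reagents that add atoms: none
Why: Fluoride-induced cleavage of the two aryl silyl ethers, buffered with acetic acid so that the catecholate neither oxidises nor attacks the ester, should release the target with all three stereocentres untouched.

**Compound list**

1 | 3-bromo-2-methylphenol | Cc1c(O)cccc1Br | starting material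
2 | 1-bromo-3-(methoxymethoxy)-2-methylbenzene | COCOc1cccc(Br)c1C | intermediate
3 | methyl isobutyrate (methyl 2-methylpropanoate) | COC(=O)C(C)C | starting material
4 | lithium 1-methoxy-2-methylprop-1-en-1-olate (enolate of 3, formed in the flask) | [Li+].COC([O-])=C(C)C | intermediate
5 | methyl 2-[3-(methoxymethoxy)-2-methylphenyl]-2-methylpropanoate | COCOc1cccc(C(C)(C)C(=O)OC)c1C | intermediate
6 | 2-[3-(methoxymethoxy)-2-methylphenyl]-2-methylpropan-1-ol | COCOc1cccc(C(C)(C)CO)c1C | intermediate
7 | lithium 2-[4-lithio-3-(methoxymethoxy)-2-methylphenyl]-2-methylpropan-1-olate (formed in the flask) | [Li]c1ccc(C(C)(C)CO[Li])c(C)c1OCOC | intermediate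
8 | 2-[3-(methoxymethoxy)-2,4-dimethylphenyl]-2-methylpropan-1-ol | COCOc1c(C)ccc(C(C)(C)CO)c1C | intermediate
9 | 2-[3-(methoxymethoxy)-2,4-dimethylphenyl]-2-methylpropanal | COCOc1c(C)ccc(C(C)(C)C=O)c1C | intermediate
10 | methyl bis(2,2,2-trifluoroethyl)phosphonoacetate | COC(=O)CP(=O)(OCC(F)(F)F)OCC(F)(F)F | starting material
11 | potassium salt of the carbanion of 10 (formed in the flask) | [K+].COC(=O)[CH-]P(=O)(OCC(F)(F)F)OCC(F)(F)F | intermediate
12 | methyl (Z)-4-[3-(methoxymethoxy)-2,4-dimethylphenyl]-4-methylpent-2-enoate | COCOc1c(C)ccc(C(C)(C)/C=C\C(=O)OC)c1C | intermediate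
13 | (Z)-4-[3-(methoxymethoxy)-2,4-dimethylphenyl]-4-methylpent-2-en-1-ol | COCOc1c(C)ccc(C(C)(C)/C=C\CO)c1C | intermediate
14 | (Z)-4-[3-(methoxymethoxy)-2,4-dimethylphenyl]-4-methylpent-2-en-1-yl methyl carbonate | COCOc1c(C)ccc(C(C)(C)/C=C\COC(=O)OC)c1C | intermediate
15 | 3-[(Z)-5-(methoxycarbonyloxy)-2-methylpent-3-en-2-yl]-2,6-dimethylphenol (chlorine-free key-step precursor) | COC(=O)OC/C=C\C(C)(C)c1ccc(C)c(O)c1C | intermediate
16 | 4-chloro-3-[(Z)-5-(methoxycarbonyloxy)-2-methylpent-3-en-2-yl]-2,6-dimethylphenol (key-step precursor as used) | COC(=O)OC/C=C\C(C)(C)c1c(Cl)cc(C)c(O)c1C | intermediate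
17 | (10S)-6-chloro-11-nordrima-2,5,7-trien-9-one [(8aS)-4-chloro-2,5,5,8a-tetramethyl-8,8a-dihydronaphthalen-1(5H)-one] | CC1=CC(Cl)=C2C(C)(C)C=CC[C@]2(C)C1=O | intermediate
18 | lithium (5S,10S)-11-nordrima-2,6,8-trien-9-olate (formed in the flask) | [Li+].CC1=C([O-])[C@@]2(C)CC=CC(C)(C)[C@@H]2C=C1 | intermediate
19 | (5S,10S)-11-nordrima-2,6-dien-9-one, both C8 epimers (formed in the flask) | CC1C=C[C@H]2C(C)(C)C=CC[C@]2(C)C1=O | intermediate
20 | (5S,10S)-11-nordrima-2,7-dien-9-one [(4aS,8aS)-2,5,5,8a-tetramethyl-4a,5,8,8a-tetrahydronaphthalen-1(4H)-one] | CC1=CC[C@H]2C(C)(C)C=CC[C@]2(C)C1=O | intermediate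
21 | (5S,10S)-11-nordrim-7-en-9-one [(4aS,8aS)-2,5,5,8a-tetramethyl-4a,5,6,7,8,8a-hexahydronaphthalen-1(4H)-one] | CC1=CC[C@H]2C(C)(C)CCC[C@]2(C)C1=O | intermediate
22 | (5S,10S)-drima-7,9(11)-diene [(4aS,8aS)-2,5,5,8a-tetramethyl-1-methylidene-1,4,4a,5,6,7,8,8a-octahydronaphthalene] | CC1=CC[C@H]2C(C)(C)CCC[C@]2(C)C1=C | intermediate
23 | B-[(5S,9S,10R)-drim-7-en-11-yl]-9-borabicyclo[3.3.1]nonane (formed in the flask) | CC1=CC[C@H]2C(C)(C)CCC[C@]2(C)[C@H]1CB1C2CCCC1CCC2 | intermediate
24 | (−)-drimenol, [(1S,4aS,8aS)-2,5,5,8a-tetramethyl-1,4,4a,5,6,7,8,8a-octahydronaphthalen-1-yl]methanol | CC1=CC[C@H]2C(C)(C)CCC[C@]2(C)[C@H]1CO | intermediate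
25 | caffeic acid | OC(=O)/C=C/c1ccc(O)c(O)c1 | starting material
26 | tert-butyldimethylsilyl (E)-3-[3,4-bis(tert-butyldimethylsilyloxy)phenyl]prop-2-enoate (formed in the flask) | CC(C)(C)[Si](C)(C)OC(=O)/C=C/c1ccc(O[Si](C)(C)C(C)(C)C)c(O[Si](C)(C)C(C)(C)C)c1 | intermediate
27 | (E)-3-[3,4-bis(tert-butyldimethylsilyloxy)phenyl]prop-2-enoic acid | OC(=O)/C=C/c1ccc(O[Si](C)(C)C(C)(C)C)c(O[Si](C)(C)C(C)(C)C)c1 | intermediate
28 | (5S,9S,10S)-drim-7-en-11-yl (E)-3-[3,4-bis(tert-butyldimethylsilyloxy)phenyl]prop-2-enoate | CC1=CC[C@H]2C(C)(C)CCC[C@]2(C)[C@H]1COC(=O)/C=C/c1ccc(O[Si](C)(C)C(C)(C)C)c(O[Si](C)(C)C(C)(C)C)c1 | intermediate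
29 | (5S,9S,10S)-drim-7-en-11-yl (E)-3-(3,4-dihydroxyphenyl)prop-2-enoate, drimenyl caffeate (CNP0265201.1) | CC1=CC[C@H]2C(C)(C)CCC[C@]2(C)[C@H]1COC(=O)/C=C/c1ccc(O)c(O)c1 | target

**Step count.** Total: 18 steps. Longest linear sequence: 17 steps (steps 1–15, 17 and 18); step 16 is a one-step side branch.

**Steps most likely to fail**

1. Step 11 (new method). The processes at risk are sluggish ionisation of the hindered Z-carbonate to the anti allyl complex, diversion of the phenoxide to ipso attack at C6 or to intermolecular O-allylation, and insufficient discrimination of the two faces of C10 by the ligand. The fallback uses known chemistry, leaves the route at 13 and rejoins it at 17. Compound 13 is converted with MsCl, LiCl and 2,6-lutidine in DMF at 0 °C into the allylic chloride 1-[(Z)-5-chloro-2-methylpent-3-en-2-yl]-3-(methoxymethoxy)-2,4-dimethylbenzene F1. Methanolic HCl then frees 3-[(Z)-5-chloro-2-methylpent-3-en-2-yl]-2,6-dimethylphenol F2, and NCS in MeCN gives 4-chloro-3-[(Z)-5-chloro-2-methylpent-3-en-2-yl]-2,6-dimethylphenol F3. Treatment of F3 with KOtBu in toluene–t-BuOH at high dilution should close ring A by the classical uncatalysed SN2 C-alkylation of a 2,6-disubstituted phenoxide at its ortho carbon, giving racemic 6-chloro-11-nordrima-2,5,7-trien-9-one F4. Preparative chromatography on a chiral stationary phase then separates the enantiomers, and the 10S enantiomer is 17.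

2. Step 12. The processes at risk are protonation of the C5 carbanion from the β face (cis fusion), over-reduction of the carbonyl by excess metal, and incomplete reductive cleavage of the C6–Cl bond. The fallback leaves the route at 17 and rejoins it at 21, so that step 13 is bypassed as well. Hydrogenation of 17 over Pd/C in EtOAc with Et3N under 3 atm of H2 should remove the chlorine and saturate all three alkenes, hydrogen being delivered to C5 from the α face opposite the angular methyl, to give (5S,10S)-11-nordriman-9-one F5 as a mixture of C8 epimers. LiN(iPr)2 and Me3SiCl in THF at −78 °C then give the silyl enol ether (5S,10S)-9-(trimethylsilyloxy)-11-nordrim-8-ene F6, regiochemically unambiguous because C10 is quaternary. Saegusa–Ito oxidation with Pd(OAc)2 in MeCN returns the 7-en-9-one 21.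

3. Step 10. The processes at risk are attack of the electrophilic chlorine on the Z-alkene or ipso at the methyl-bearing ortho carbons instead of C6, and stalling next to the tertiary alkyl group. The fallback leaves the route at 12 and rejoins it at 16; the chlorine is introduced while the alkene is still an electron-poor enoate. HCl in MeOH converts 12 into methyl (Z)-4-(3-hydroxy-2,4-dimethylphenyl)-4-methylpent-2-enoate F7. NCS gives methyl (Z)-4-(6-chloro-3-hydroxy-2,4-dimethylphenyl)-4-methylpent-2-enoate F8, and i-Bu2AlH (3.5 equiv) at −78 °C reduces it to 4-chloro-3-[(Z)-5-hydroxy-2-methylpent-3-en-2-yl]-2,6-dimethylphenol F9. Excess ClCO2Me and pyridine give the bis-carbonate (Z)-4-[6-chloro-3-(methoxycarbonyloxy)-2,4-dimethylphenyl]-4-methylpent-2-en-1-yl methyl carbonate F10, from which pyrrolidine at 0 °C should remove only the far more electrophilic aryl carbonate to give 16.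

**Further compounds**

F1 | step 11 | 1-[(Z)-5-chloro-2-methylpent-3-en-2-yl]-3-(methoxymethoxy)-2,4-dimethylbenzene | COCOc1c(C)ccc(C(C)(C)/C=C\CCl)c1C
F2 | step 11 | 3-[(Z)-5-chloro-2-methylpent-3-en-2-yl]-2,6-dimethylphenol | ClC/C=C\C(C)(C)c1ccc(C)c(O)c1C
F3 | step 11 | 4-chloro-3-[(Z)-5-chloro-2-methylpent-3-en-2-yl]-2,6-dimethylphenol | ClC/C=C\C(C)(C)c1c(Cl)cc(C)c(O)c1C
F4 | step 11 | racemic 6-chloro-11-nordrima-2,5,7-trien-9-one | CC1=CC(Cl)=C2C(C)(C)C=CCC2(C)C1=O
F5 | step 12 | (5S,10S)-11-nordriman-9-one, both C8 epimers | CC1CC[C@H]2C(C)(C)CCC[C@]2(C)C1=O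
F6 | step 12 | (5S,10S)-9-(trimethylsilyloxy)-11-nordrim-8-ene | CC1=C(O[Si](C)(C)C)[C@@]2(C)CCCC(C)(C)[C@@H]2CC1
F7 | step 10 | methyl (Z)-4-(3-hydroxy-2,4-dimethylphenyl)-4-methylpent-2-enoate | COC(=O)/C=C\C(C)(C)c1ccc(C)c(O)c1C
F8 | step 10 | methyl (Z)-4-(6-chloro-3-hydroxy-2,4-dimethylphenyl)-4-methylpent-2-enoate | COC(=O)/C=C\C(C)(C)c1c(Cl)cc(C)c(O)c1C
F9 | step 10 | 4-chloro-3-[(Z)-5-hydroxy-2-methylpent-3-en-2-yl]-2,6-dimethylphenol | OC/C=C\C(C)(C)c1c(Cl)cc(C)c(O)c1C
F10 | step 10 | (Z)-4-[6-chloro-3-(methoxycarbonyloxy)-2,4-dimethylphenyl]-4-methylpent-2-en-1-yl methyl carbonate | COC(=O)OC/C=C\C(C)(C)c1c(Cl)cc(C)c(OC(=O)OC)c1C
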